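**Retrosynthetic overview**
1. Ring letters: flavanone unit = A (phloroglucinol ring), C (pyranone), B (catechol ring); flavone unit = D (phloroglucinol ring, bonded to ring B), E (pyrone), F (catechol ring). Last disconnection: eight benzyl ethers, removed by neutral hydrogenolysis.
2. Key disconnection: rings C and E are opened together to one acyclic biaryl carrying an alkylidene β-ketoester (on ring B) and a MOM-masked 2-hydroxyaryl 1,3-diketone (on ring D). Forward, an asymmetric oxa-Michael addition closes ring C and sets C2, then acid closes ring E in the same pot.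
3. Alkylidene C=C: Knoevenagel condensation of a biaryl aldehyde with the ring A tert-butyl β-ketoester.
4. Ring B–ring D bond: Suzuki–Miyaura coupling of a 2-formylarylboron species with an iodo diketone; the diketone comes from a Claisen condensation.
5. Ring order: the four benzene rings are bought (A and D both from phloroacetophenone); ring C closes first, ring E second.

Assumption: only C2 is stereodefined in the given SMILES (R by CIP: O1 > aryl > C3 > H); the sense of the ring B–ring D biaryl axis is unspecified and is left uncontrolled.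

**Route**

Step 1
Reactants: 1 (2,4,6-trihydroxyacetophenone)
Product: 2 1-[2,4-bis(benzyloxy)-6-hydroxyphenyl]ethan-1-one
Conditions: BnBr (2.1 equiv), K2CO3 (2.5 equiv), DMF, rt
Reagents that add atoms: benzyl bromide, BrCc1ccccc1
Why: Williamson etherification in which K2CO3 ionises only the two non-chelated phenols, the third OH being hydrogen-bonded to the acetyl group and left free.

Step 2
Reactants: 2 (1-[2,4-bis(benzyloxy)-6-hydroxyphenyl]ethan-1-one)
Product: 3 1-[4,6-bis(benzyloxy)-2-hydroxy-3-iodophenyl]ethan-1-one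
Conditions: NIS (1.05 equiv), DMF, 0 °C to rt, dark
Reagents that add atoms: N-iodosuccinimide, O=C1CCC(=O)N1I
Why: Electrophilic aromatic iodination ortho to the chelated phenol, the position between OH and OBn being less crowded than the one between two OBn groups, as in the known ortho-halogenation of 2-hydroxy-4,6-dialkoxyacetophenones.

Step 3
Reactants: 3 (1-[4,6-bis(benzyloxy)-2-hydroxy-3-iodophenyl]ethan-1-one)
Product: 4 1-[4,6-bis(benzyloxy)-3-iodo-2-(methoxymethoxy)phenyl]ethan-1-one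
Conditions: NaH (1.3 equiv), MOMCl (1.3 equiv), DMF, 0 °C to rt
Reagents that add atoms: chloromethyl methyl ether, COCCl
Why: Williamson-type O-alkylation of the sodium phenoxide (NaH is needed for the chelated, flanked phenol), installing the only acid-labile ether of the route on the oxygen that must later close ring E.

Step 4
Reactants: 4 (1-[4,6-bis(benzyloxy)-3-iodo-2-(methoxymethoxy)phenyl]ethan-1-one); 5 (methyl 3,4-bis(benzyloxy)benzoate)
Product: 6 1-[4,6-bis(benzyloxy)-3-iodo-2-(methoxymethoxy)phenyl]-3-[3,4-bis(benzyloxy)phenyl]propane-1,3-dione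
Conditions: NaH (3 equiv), THF, 65 °C; then AcOH (aq), 0 °C
Reagents that add atoms: none
Why: Crossed Claisen condensation of the methyl ketone enolate with a non-enolisable ester, driven by formation of the stabilised sodium diketonate.

Step 5
Reactants: 7 (3,4-bis(benzyloxy)benzaldehyde)
Product: 8 4,5-bis(benzyloxy)-2-bromobenzaldehyde
Conditions: Br2 (1.05 equiv), NaOAc, AcOH, rt
Reagents that add atoms: bromine, BrBr
Why: Electrophilic aromatic bromination para to the 3-benzyloxy group and ortho to the formyl group, the standard regiochemistry of 3,4-dialkoxybenzaldehydes, with NaOAc buffering HBr so the benzyl ethers survive.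

Step 6
Reactants: 8 (4,5-bis(benzyloxy)-2-bromobenzaldehyde, 1.4 equiv); 6 (iodo diketone from step 4)
Product: 10 4,5-bis(benzyloxy)-2-{4,6-bis(benzyloxy)-3-[3-(3,4-bis(benzyloxy)phenyl)-3-oxopropanoyl]-2-(methoxymethoxy)phenyl}benzaldehyde, via pinacol boronate 9 (not isolated)
Conditions: B2pin2, PdCl2(dppf) (3 mol %), KOAc, 1,4-dioxane, 90 °C; then 6, Pd(OAc)2 (5 mol %), SPhos (10 mol %), K3PO4 (aq), 90 °C
Reagents that add atoms: bis(pinacolato)diboron, CC1(C)OB(OC1(C)C)B1OC(C)(C)C(C)(C)O1 (boryl group of 9)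
Why: Miyaura borylation followed by Suzuki–Miyaura coupling in one pot, with boron placed on the formyl-bearing ring to avoid a protodeboronation-prone 2,6-dialkoxyarylboron species, SPhos enabling the tri-ortho-substituted biaryl and the diketone carried as its potassium enolate.

Step 7
Reactants: 2 (1-[2,4-bis(benzyloxy)-6-hydroxyphenyl]ethan-1-one)
Product: 11 tert-butyl 3-[2,4-bis(benzyloxy)-6-hydroxyphenyl]-3-oxopropanoate
Conditions: LiN(SiMe3)2 (3.2 equiv), THF, −78 °C; Boc2O (1.1 equiv), −78 to 0 °C; then AcOH (aq)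
Reagents that add atoms: di-tert-butyl dicarbonate, CC(C)(C)OC(=O)OC(=O)OC(C)(C)C
Why: Claisen-type C-acylation of the phenoxide–enolate dianion by Boc2O (any O-Boc carbonate formed first converges on the same product by Baker–Venkataraman-type O-to-C transfer under excess base), the tert-butyl ester preventing lactonisation to a 4-hydroxycoumarin.

Step 8
Reactants: 10 (biaryl aldehyde from step 6); 11 (tert-butyl 3-[2,4-bis(benzyloxy)-6-hydroxyphenyl]-3-oxopropanoate, 1.3 equiv)
Product: 12 tert-butyl 2-[2,4-bis(benzyloxy)-6-hydroxybenzoyl]-3-{4,5-bis(benzyloxy)-2-[4,6-bis(benzyloxy)-3-(3-(3,4-bis(benzyloxy)phenyl)-3-oxopropanoyl)-2-(methoxymethoxy)phenyl]phenyl}prop-2-enoate (E/Z mixture)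
Conditions: piperidine (20 mol %), AcOH (20 mol %), 4 Å molecular sieves, toluene, rt to 40 °C
Reagents that add atoms: none
Why: Knoevenagel condensation through the piperidinium iminium of the aldehyde, the β-ketoester being the most accessible active methylene while the hindered diaryl diketone does not compete.

Step 9
Reactants: 12 (alkylidene β-ketoester from step 8)
Product: 14 (2R)-5,7-bis(benzyloxy)-2-{4,5-bis(benzyloxy)-2-[5,7-bis(benzyloxy)-2-(3,4-bis(benzyloxy)phenyl)-4-oxo-4H-chromen-8-yl]phenyl}chroman-4-one, via chromanone tert-butyl ester 13 (not isolated)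
Conditions: 9-amino-9-deoxy-epi-quinidine or -epi-quinine 3,5-bis(trifluoromethyl)phenyl thiourea (20 mol %, pseudoenantiomer chosen for the 2R configuration), toluene, −25 °C; then TsOH·H2O (2 equiv), MeOH (10 equiv), 80 °C
Reagents that add atoms: none
Why: Proposed new method: a telescoped double heterocyclisation in which the thiourea binds the alkylidene β-ketoester while the quinuclidine nitrogen delivers the ring A phenol to one alkene face (intramolecular asymmetric oxa-Michael addition closing ring C and setting C2 as R; closest known reaction: cinchona-thiourea cyclisation of 2-hydroxyaryl alkylidene β-ketoesters followed by TsOH decarboxylation), ring D having no free phenol that could intercept the alkene, after which the acid stage expels isobutene and CO2, cleaves the single MOM ether and cyclodehydrates the freed 2-hydroxyaryl 1,3-diketone to the flavone (ring E, the classical diketone-to-flavone cyclodehydration) with the benzyl ether on the other ortho oxygen fixing the 8-aryl regiochemistry.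

Step 10
Reactants: 14 (octabenzyl ether from step 9)
Product: 15 (2R)-2-{2-[2-(3,4-dihydroxyphenyl)-5,7-dihydroxy-4-oxo-4H-chromen-8-yl]-4,5-dihydroxyphenyl}-5,7-dihydroxychroman-4-one
Conditions: H2 (1 atm), 10% Pd/C, THF/MeOH, rt
Reagents that add atoms: none
Why: Hydrogenolysis of the eight benzyl ethers under neutral conditions, so that C2 (prone to base-induced ring opening once the ring B para-OH is free) keeps its R configuration while the flavone C2=C3 bond and the chromanone C2–O bond are left intact at 1 atm and rt.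

**Compound list**
1 | 2,4,6-trihydroxyacetophenone | CC(=O)c1c(O)cc(O)cc1O | starting material
2 | 1-[2,4-bis(benzyloxy)-6-hydroxyphenyl]ethan-1-one | CC(=O)c1c(O)cc(OCc2ccccc2)cc1OCc1ccccc1 | intermediate
3 | 1-[4,6-bis(benzyloxy)-2-hydroxy-3-iodophenyl]ethan-1-one | CC(=O)c1c(O)c(I)c(OCc2ccccc2)cc1OCc1ccccc1 | intermediate
4 | 1-[4,6-bis(benzyloxy)-3-iodo-2-(methoxymethoxy)phenyl]ethan-1-one | CC(=O)c1c(OCOC)c(I)c(OCc2ccccc2)cc1OCc1ccccc1 | intermediate
5 | methyl 3,4-bis(benzyloxy)benzoate | COC(=O)c1ccc(OCc2ccccc2)c(OCc2ccccc2)c1 | starting material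
6 | 1-[4,6-bis(benzyloxy)-3-iodo-2-(methoxymethoxy)phenyl]-3-[3,4-bis(benzyloxy)phenyl]propane-1,3-dione | O=C(CC(=O)c1ccc(OCc2ccccc2)c(OCc2ccccc2)c1)c1c(OCOC)c(I)c(OCc2ccccc2)cc1OCc1ccccc1 | intermediate
7 | 3,4-bis(benzyloxy)benzaldehyde | O=Cc1ccc(OCc2ccccc2)c(OCc2ccccc2)c1 | starting material
8 | 4,5-bis(benzyloxy)-2-bromobenzaldehyde | O=Cc1cc(OCc2ccccc2)c(OCc2ccccc2)cc1Br | intermediate
9 | 4,5-bis(benzyloxy)-2-(4,4,5,5-tetramethyl-1,3,2-dioxaborolan-2-yl)benzaldehyde (not isolated) | O=Cc1cc(OCc2ccccc2)c(OCc2ccccc2)cc1B1OC(C)(C)C(C)(C)O1 | intermediate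
10 | 4,5-bis(benzyloxy)-2-{4,6-bis(benzyloxy)-3-[3-(3,4-bis(benzyloxy)phenyl)-3-oxopropanoyl]-2-(methoxymethoxy)phenyl}benzaldehyde | O=Cc1cc(OCc2ccccc2)c(OCc2ccccc2)cc1-c1c(OCc2ccccc2)cc(OCc2ccccc2)c(C(=O)CC(=O)c2ccc(OCc3ccccc3)c(OCc3ccccc3)c2)c1OCOC | intermediate
11 | tert-butyl 3-[2,4-bis(benzyloxy)-6-hydroxyphenyl]-3-oxopropanoate | CC(C)(C)OC(=O)CC(=O)c1c(O)cc(OCc2ccccc2)cc1OCc1ccccc1 | intermediate
12 | tert-butyl 2-[2,4-bis(benzyloxy)-6-hydroxybenzoyl]-3-{4,5-bis(benzyloxy)-2-[4,6-bis(benzyloxy)-3-(3-(3,4-bis(benzyloxy)phenyl)-3-oxopropanoyl)-2-(methoxymethoxy)phenyl]phenyl}prop-2-enoate (E/Z mixture) | CC(C)(C)OC(=O)C(=Cc1cc(OCc2ccccc2)c(OCc2ccccc2)cc1-c1c(OCc2ccccc2)cc(OCc2ccccc2)c(C(=O)CC(=O)c2ccc(OCc3ccccc3)c(OCc3ccccc3)c2)c1OCOC)C(=O)c1c(O)cc(OCc2ccccc2)cc1OCc1ccccc1 | intermediate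
13 | tert-butyl (2R)-5,7-bis(benzyloxy)-2-{4,5-bis(benzyloxy)-2-[4,6-bis(benzyloxy)-3-(3-(3,4-bis(benzyloxy)phenyl)-3-oxopropanoyl)-2-(methoxymethoxy)phenyl]phenyl}-4-oxochromane-3-carboxylate (C3 epimers, partly enolised; not isolated) | O=C1C(C(=O)OC(C)(C)C)[C@H](c2cc(OCc3ccccc3)c(OCc3ccccc3)cc2-c2c(OCc3ccccc3)cc(OCc3ccccc3)c(C(=O)CC(=O)c3ccc(OCc4ccccc4)c(OCc4ccccc4)c3)c2OCOC)Oc2cc(OCc3ccccc3)cc(OCc3ccccc3)c21 | intermediate
14 | (2R)-5,7-bis(benzyloxy)-2-{4,5-bis(benzyloxy)-2-[5,7-bis(benzyloxy)-2-(3,4-bis(benzyloxy)phenyl)-4-oxo-4H-chromen-8-yl]phenyl}chroman-4-one | O=C1C[C@H](c2cc(OCc3ccccc3)c(OCc3ccccc3)cc2-c2c(OCc3ccccc3)cc(OCc3ccccc3)c3c(=O)cc(-c4ccc(OCc5ccccc5)c(OCc5ccccc5)c4)oc23)Oc2cc(OCc3ccccc3)cc(OCc3ccccc3)c21 | intermediate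
15 | (2R)-2-{2-[2-(3,4-dihydroxyphenyl)-5,7-dihydroxy-4-oxo-4H-chromen-8-yl]-4,5-dihydroxyphenyl}-5,7-dihydroxychroman-4-one (CNP0228504.1) | O=C1C[C@H](c2cc(O)c(O)cc2-c2c(O)cc(O)c3c(=O)cc(-c4ccc(O)c(O)c4)oc23)Oc2cc(O)cc(O)c21 | target

**Step count and risks**

Total step count: 10. Longest linear sequence: 8 steps (steps 1, 2, 3, 4, 6, 8, 9, 10; compounds 1 → 2 → 3 → 4 → 6 → 10 → 12 → 14 → 15).

Three steps most likely to fail:

Step 9. The acidic 1,3-diketone may tie up the amine of the bifunctional catalyst, and the very hindered ortho-biaryl group on the alkene may erode the enantioselectivity. The absolute sense of induction must be checked by circular dichroism; the pseudoenantiomer of the catalyst that furnishes the 2R chromanone is used. The fallback sets out from 12 and returns at 14, moving stereocontrol from catalysis to separation. 12 is cyclised with Et3N (20 mol %, toluene, rt) to the racemic chromanone tert-butyl ester F1, which goes through the same TsOH·H2O/MeOH stage to the racemic octabenzyl ether F2. Preparative chiral SFC on an amylose tris(3,5-dimethylphenylcarbamate) phase then gives 14. The (2S)-enantiomer F3 is recycled to F2 by DBU-induced ring opening and re-closure.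

Step 6. The coupling builds a tri-ortho-substituted biaryl from a 2-formylarylboronate, which can protodeboronate, in the presence of a chelating diketone enolate. The fallback sets out from 8 and 4 and returns at 10; the biaryl bond is made before the diketone exists and with the aldehyde masked. 8 is converted into the dimethyl acetal F4 (HC(OMe)3, cat. TsOH, MeOH) and borylated to the isolated pinacol boronate acetal F5 (B2pin2, PdCl2(dppf), KOAc). F5 is coupled with methyl ketone 4 (Pd(OAc)2/SPhos, K3PO4) to the biaryl ketone acetal F6. Claisen condensation of F6 with 5 (NaH, THF) gives the diketone acetal F7, and PPTS in wet acetone at rt releases the aldehyde to give 10, leaving the aryl MOM ether intact.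

Step 8. The aldehyde is electron-rich and flanked by a 2,6-disubstituted aryl ring, so the condensation may stall, or the product may cyclise racemically on prolonged heating with amine. The fallback sets out from 10 and returns at 12, replacing the carbonyl condensation by addition–elimination on a preformed imine. 10 and aniline (4 Å molecular sieves, toluene) give the N-phenyl imine F8. Mannich addition of 11 (PhCO2H 10 mol %, toluene, 40 °C) followed by β-elimination of aniline gives 12.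

**Further compounds**
F1 | step 9 | racemic tert-butyl 5,7-bis(benzyloxy)-2-{4,5-bis(benzyloxy)-2-[4,6-bis(benzyloxy)-3-(3-(3,4-bis(benzyloxy)phenyl)-3-oxopropanoyl)-2-(methoxymethoxy)phenyl]phenyl}-4-oxochromane-3-carboxylate | O=C1C(C(=O)OC(C)(C)C)C(c2cc(OCc3ccccc3)c(OCc3ccccc3)cc2-c2c(OCc3ccccc3)cc(OCc3ccccc3)c(C(=O)CC(=O)c3ccc(OCc4ccccc4)c(OCc4ccccc4)c3)c2OCOC)Oc2cc(OCc3ccccc3)cc(OCc3ccccc3)c21
F2 | step 9 | racemic 5,7-bis(benzyloxy)-2-{4,5-bis(benzyloxy)-2-[5,7-bis(benzyloxy)-2-(3,4-bis(benzyloxy)phenyl)-4-oxo-4H-chromen-8-yl]phenyl}chroman-4-one | O=C1CC(c2cc(OCc3ccccc3)c(OCc3ccccc3)cc2-c2c(OCc3ccccc3)cc(OCc3ccccc3)c3c(=O)cc(-c4ccc(OCc5ccccc5)c(OCc5ccccc5)c4)oc23)Oc2cc(OCc3ccccc3)cc(OCc3ccccc3)c21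
F3 | step 9 | (2S)-5,7-bis(benzyloxy)-2-{4,5-bis(benzyloxy)-2-[5,7-bis(benzyloxy)-2-(3,4-bis(benzyloxy)phenyl)-4-oxo-4H-chromen-8-yl]phenyl}chroman-4-one | O=C1C[C@@H](c2cc(OCc3ccccc3)c(OCc3ccccc3)cc2-c2c(OCc3ccccc3)cc(OCc3ccccc3)c3c(=O)cc(-c4ccc(OCc5ccccc5)c(OCc5ccccc5)c4)oc23)Oc2cc(OCc3ccccc3)cc(OCc3ccccc3)c21
F4 | step 6 | 1,2-bis(benzyloxy)-4-bromo-5-(dimethoxymethyl)benzene | COC(OC)c1cc(OCc2ccccc2)c(OCc2ccccc2)cc1Br
F5 | step 6 | 2-[4,5-bis(benzyloxy)-2-(dimethoxymethyl)phenyl]-4,4,5,5-tetramethyl-1,3,2-dioxaborolane | COC(OC)c1cc(OCc2ccccc2)c(OCc2ccccc2)cc1B1OC(C)(C)C(C)(C)O1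
F6 | step 6 | 1-[4,6-bis(benzyloxy)-3-(4,5-bis(benzyloxy)-2-(dimethoxymethyl)phenyl)-2-(methoxymethoxy)phenyl]ethan-1-one | COC(OC)c1cc(OCc2ccccc2)c(OCc2ccccc2)cc1-c1c(OCc2ccccc2)cc(OCc2ccccc2)c(C(C)=O)c1OCOC
F7 | step 6 | 1-[4,6-bis(benzyloxy)-3-(4,5-bis(benzyloxy)-2-(dimethoxymethyl)phenyl)-2-(methoxymethoxy)phenyl]-3-[3,4-bis(benzyloxy)phenyl]propane-1,3-dione | COC(OC)c1cc(OCc2ccccc2)c(OCc2ccccc2)cc1-c1c(OCc2ccccc2)cc(OCc2ccccc2)c(C(=O)CC(=O)c2ccc(OCc3ccccc3)c(OCc3ccccc3)c2)c1OCOC
F8 | step 8 | (E)-N-phenyl imine of 10: 1-[4,6-bis(benzyloxy)-2-(methoxymethoxy)-3-(4,5-bis(benzyloxy)-2-[(phenylimino)methyl]phenyl)phenyl]-3-[3,4-bis(benzyloxy)phenyl]propane-1,3-dione | c1ccccc1/N=C/c1cc(OCc2ccccc2)c(OCc2ccccc2)cc1-c1c(OCc2ccccc2)cc(OCc2ccccc2)c(C(=O)CC(=O)c2ccc(OCc3ccccc3)c(OCc3ccccc3)c2)c1OCOC
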